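**Plan**
Locants follow the atom order of the target SMILES. The ring C9–C10–C11–C18–C16–C15 (C16=O, C19 on C18, C28 on C11) is a carvone ring carrying one extra carbon on its β-carbon, and the C12–C14 bridge ties its α′-carbon C15 to that β-carbon C11; one enolate cascade can therefore build the bicyclo[2.2.2]octanone.
Retrosynthetic cuts, in order: C2–C3 (diene arm); C23–C24, O27–C25 and C28–C22 (lactone and ring B); C12–C13; then C15–C14, C12–C11 and C18–C20 together; last C11–C28.
Forward: (R)-carvone (1) is cleaved at the isopropenyl group, ketalised, and turned into a 3-(alkoxymethyl) enone by 1,2-addition and oxidative 1,3-transposition; the cascade then closes the bicycle and attaches the allyl arm.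
After that the sulfone becomes the C12 methyl alkene, the allyl arm and C28 are joined to give ring B, ketone reduction closes the lactone, and the diene arm is coupled last.
Stereochemistry: C9 is the carvone stereocentre and steers C15 and C11 (and, relayed by the sulfonyl group, C18) in the cascade; C22 equilibrates next to the C28 ketone, C28 comes from hydride attack away from the C19 methyl, and C23 from convex-face methylation.

Key step: step 6

Remark: the C28 oxygen is carried as a 4-methoxybenzyl ether so that it can be freed without touching the dioxolane; the three bridges are called a (C9–C10), b (C12–C14) and c (C16–C18).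

**Step 1**
Reactants: 1 (R)-carvone
Product: 3 (5R)-5-acetyl-2-methylcyclohex-2-en-1-one, via ozonide 2 (not isolated)
Conditions: O3, CH2Cl2, −78 °C; then Me2S, −78 °C to rt
Reagents that add atoms: ozone, [O-][O+]=O
Why: Ozonolysis with reductive work-up should cleave the electron-rich 1,1-disubstituted isopropenyl alkene much faster than the electron-poor enone alkene and does not touch the C5 stereocentre.

**Step 2**
Reactants: 3 (5R)-5-acetyl-2-methylcyclohex-2-en-1-one
Product: 4 (5R)-2-methyl-5-(2-methyl-1,3-dioxolan-2-yl)cyclohex-2-en-1-one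
Conditions: Me3SiOCH2CH2OSiMe3, Me3SiOTf (cat.), CH2Cl2, −78 °C
Reagents that add atoms: 1,2-bis(trimethylsilyloxy)ethane, C[Si](C)(C)OCCO[Si](C)(C)C
Why: Silyl triflate-catalysed ketalisation with the bis-silyl glycol ether at low temperature should convert only the saturated methyl ketone, the conjugated ketone being far less electrophilic, and is too mild to enolise C5.

**Step 3**
Reactants: 5 4-methoxybenzyl alcohol; 6 tributyl(iodomethyl)stannane
Product: 8 tributyl{[(4-methoxybenzyl)oxy]methyl}stannane, via sodium 4-methoxybenzyl oxide 7 (not isolated)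
Conditions: NaH, THF/DMF, 0 °C; then 6, 0 °C to rt
Reagents that add atoms: none
Why: Williamson ether synthesis, in which the iodomethyl stannane is an unhindered primary SN2 electrophile.

**Step 4**
Reactants: 4 (5R)-2-methyl-5-(2-methyl-1,3-dioxolan-2-yl)cyclohex-2-en-1-one; 8 tributyl{[(4-methoxybenzyl)oxy]methyl}stannane
Product: 10 (5R)-1-{[(4-methoxybenzyl)oxy]methyl}-2-methyl-5-(2-methyl-1,3-dioxolan-2-yl)cyclohex-2-en-1-ol as a mixture of C1 epimers, via {[(4-methoxybenzyl)oxy]methyl}lithium 9 (not isolated)
Conditions: 8, n-BuLi, THF, −78 °C; then 4, −78 °C; then H2O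
Reagents that add atoms: none
Why: Tin–lithium exchange gives the α-alkoxymethyllithium, which should add 1,2 to the enone carbonyl at −78 °C before any [1,2]-Wittig shift can occur, and both carbinol epimers serve because this centre is lost in step 5.

**Step 5**
Reactants: 10 tertiary allylic alcohol
Product: 11 (5S)-3-{[(4-methoxybenzyl)oxy]methyl}-2-methyl-5-(2-methyl-1,3-dioxolan-2-yl)cyclohex-2-en-1-one
Conditions: [C5H5NH][CrO3Cl], 4 Å molecular sieves, CH2Cl2, rt
Reagents that add atoms: pyridinium chlorochromate, [O-][Cr](=O)(=O)Cl.c1cc[nH+]cc1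
Why: Babler–Dauben oxidative transposition, in which the tertiary allylic chromate ester undergoes a [3,3] shift and is oxidised to the transposed enone, so that the old carbonyl carbon becomes the β-carbon C11 bearing C28 and the old C4 becomes the α′-carbon C15 (the stereocentre is unchanged, only its descriptor switches to S).

**Step 6**
Reactants: 11 enone; 12 phenyl vinyl sulfone; 13 allyl iodide
Product: 17 3-allyl-4-{[(4-methoxybenzyl)oxy]methyl}-3-methyl-7-(2-methyl-1,3-dioxolan-2-yl)-5-(phenylsulfonyl)bicyclo[2.2.2]octan-2-one (C9 dioxolanyl on the side of bridge c; C12 sulfonyl on the side of bridge c; C20 on the side of bridge a), via lithium dienolate 14 (not isolated), via α-sulfonyl carbanion 15 (not isolated), via bicyclic lithium enolate 16 (not isolated)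
Conditions: LiN(iPr)2, THF, −78 °C; then 12, −78 to −20 °C; then 13, HMPA, −20 °C to rt
Reagents that add atoms: none
Why: LiN(iPr)2 removes a C15 proton under kinetic control to give the cross-conjugated dienolate 14, which adds to the vinyl sulfone (C15–C14); the α-sulfonyl carbanion 15 then attacks the enone β-carbon C11 (C12–C11) and the resulting enolate 16 is C-allylated by 13 (C18–C20), the closest known reaction type being the double Michael annulation of kinetic cyclohexenone enolates with acrylates, here extended by enolate alkylation in the same flask. The one ring closure, giving ring C11–C12–C14–C15–C16–C18, is an intramolecular Michael addition that is 6-exo-trig when counted along C12–C14–C15–C9–C10–C11 (C18 outside that chain), and it completes the bicyclo[2.2.2]octanone. C15 is set by approach of 12 to the dienolate face opposite the C9 dioxolanyl group, C11 follows because the two-carbon bridge must span a single face, C12 is set by a lithium-bridged endo-type transition state that turns the sulfonyl group toward the C16 oxygen, and C18 is set by allylation of 16 on the face away from that sulfonyl group, which leaves C19 on the C12 side and puts C20 on the C10 side. The step needs α′- rather than γ-deprotonation (hindered amide base at −78 °C), C- rather than O-allylation (a soft allylic iodide on a lithium enolate with HMPA) and no proton transfer from C12–H to the enolate (a secondary alkyl sulfone is less acidic than the ketone). The enone suits the cascade because its α′- and β-carbons are exactly the two bridgeheads.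

**Step 7**
Reactants: 17 sulfonyl ketone
Product: 19 3-allyl-4-{[(4-methoxybenzyl)oxy]methyl}-3-methyl-7-(2-methyl-1,3-dioxolan-2-yl)bicyclo[2.2.2]octane-2,5-dione, via C12-lithio sulfone 18 (not isolated)
Conditions: LiN(iPr)2, THF, −78 °C; then Me3SiOOSiMe3, −78 to 0 °C
Reagents that add atoms: bis(trimethylsilyl) peroxide, C[Si](C)(C)OO[Si](C)(C)C
Why: Oxidative desulfonylation, in which the α-sulfonyl carbanion 18 should attack a peroxide oxygen and the resulting α-silyloxy sulfone collapses to the ketone with loss of benzenesulfinate, while the C16 ketone cannot enolise (bridgehead C15, quaternary C18) and is left alone by the base.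

**Step 8**
Reactants: 19 diketone
Product: 21 C12 enol triflate of 19 (C12=C14), via potassium enolate 20 (not isolated)
Conditions: KN(SiMe3)2, THF, −78 °C; then PhNTf2, −78 to 0 °C
Reagents that add atoms: N-phenylbis(trifluoromethanesulfonimide), O=S(=O)(N(c1ccccc1)S(=O)(=O)C(F)(F)F)C(F)(F)F
Why: Enol triflate formation, regiospecific because the C12 ketone can enolise only toward C14 (C11 is quaternary) and the C16 ketone has no enolisable position, so a single potassium enolate is trapped on oxygen.

**Step 9**
Reactants: 21 enol triflate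
Product: 22 3-allyl-4-{[(4-methoxybenzyl)oxy]methyl}-3,5-dimethyl-7-(2-methyl-1,3-dioxolan-2-yl)bicyclo[2.2.2]oct-5-en-2-one
Conditions: MeZnCl, Pd(PPh3)4 (5 mol %), THF, 50 °C
Reagents that add atoms: methylzinc chloride, C[Zn]Cl
Why: Negishi coupling, in which zerovalent palladium inserts into the alkenyl triflate and the methylzinc reagent delivers C13 under conditions that tolerate ketone, ketal, ether and terminal alkene, an intramolecular Heck path to the allyl group being excluded because C20 lies anti to C12 across C11–C18.

**Step 10**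
Reactants: 22 allyl ketone
Product: 24 C22 primary alcohol (3-hydroxypropyl arm on C18), via B-alkyl-9-borabicyclo[3.3.1]nonane 23 (not isolated)
Conditions: 9-BBN, THF, 0 °C to rt; then NaOH, H2O2, 0 °C
Reagents that add atoms: hydrogen peroxide, OO
Why: Hydroboration–oxidation, in which 9-BBN should add anti-Markovnikov to the monosubstituted alkene far faster than to the trisubstituted C12=C14 alkene or the shielded C16 ketone, and alkaline peroxide converts C22–B into C22–OH.

**Step 11**
Reactants: 24 mono-protected diol
Product: 25 4-(hydroxymethyl)-3-(3-hydroxypropyl)-3,5-dimethyl-7-(2-methyl-1,3-dioxolan-2-yl)bicyclo[2.2.2]oct-5-en-2-one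
Conditions: DDQ, CH2Cl2/pH 7 phosphate buffer, 0 °C to rt
Reagents that add atoms: none
Why: Oxidative cleavage of the 4-methoxybenzyl ether by DDQ (hydride abstraction, then hydrolysis of the oxocarbenium ion) under buffered conditions that leave the dioxolane intact.

**Step 12**
Reactants: 25 diol
Product: 27 ethyl (E)-enoate bearing the free C28 aldehyde (C18–CH2CH2CH=CHCO2Et; C11–CHO), via dialdehyde 26 (not isolated)
Conditions: Dess–Martin periodinane, pyridine, CH2Cl2, 0 °C to rt; then Ph3P=CHCO2Et, rt
Reagents that add atoms: ethyl (triphenylphosphoranylidene)acetate, CCOC(=O)C=P(c1ccccc1)(c1ccccc1)c1ccccc1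
Why: Dess–Martin oxidation of both primary alcohols followed in the same flask by a Wittig reaction, in which the stabilised ylide should react only with the unhindered C22 aldehyde (E alkene) because the C28 aldehyde sits on the fully substituted bridgehead C11.

**Step 13**
Reactants: 27 aldehyde enoate
Product: 28 ring B hydroxy ester (C22 CH2CO2Et arm equatorial; C28 hydroxyl equatorial and trans to it)
Conditions: SmI2, t-BuOH, THF, −78 to 0 °C
Reagents that add atoms: none
Why: SmI2-mediated ketyl–olefin reductive cyclisation, in which the aldehyde (reduced much faster than the hindered C16 ketone) gives a ketyl that adds 6-exo-trig to the enoate β-carbon C22 through a chair with the acceptor equatorial, the oxygen being expected in the unhindered equatorial site; this C28 configuration is deliberately erased in step 14.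

**Step 14**
Reactants: 28 hydroxy ester
Product: 29 ring B keto ester (C28 ketone; C22 CH2CO2Et arm equatorial)
Conditions: Dess–Martin periodinane, pyridine, CH2Cl2, rt
Reagents that add atoms: none
Why: Dess–Martin oxidation of the secondary alcohol gives the ring B ketone, next to which C22 is epimerisable and should keep its arm equatorial because the axial site is syn-axial to C10.

**Step 15**
Reactants: 29 keto ester
Product: 31 cis-fused γ-lactone (O27 axial on ring B and syn to the C19 methyl; C23 still CH2), via axial lithium alkoxide 30 (not isolated)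
Conditions: LiBH(s-Bu)3, THF, −78 to 0 °C; then H2O
Reagents that add atoms: none
Why: Reduction with a bulky trialkylborohydride, which should attack the ring B ketone equatorially, from the face opposite the syn-axial C19 methyl, to give the axial alkoxide cis to the C22 arm; this closes the lactone by 5-exo-trig acyl substitution, while the C16 ketone, flanked by bridgehead C15 and quaternary C18 and covered by the dioxolanyl group and C19, should react much more slowly.

**Step 16**
Reactants: 31 lactone
Product: 33 α-methyl lactone (C24 on the convex face and trans to C21), via lithium lactone enolate 32 (not isolated)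
Conditions: LiN(iPr)2, THF, −78 °C; then MeI, −78 to −40 °C
Reagents that add atoms: iodomethane, CI
Why: Lactone enolate alkylation, in which the enolate of the cis-fused lactone should take iodomethane on its convex face (the side of H22 and H28, trans to C21), which is also the more stable C23 configuration, and C16 offers no competing enolisation.

**Step 17**
Reactants: 33 dioxolane lactone
Product: 34 C9 methyl ketone
Conditions: 1 M HCl, THF, rt
Reagents that add atoms: water, O
Why: Acid-catalysed ketal hydrolysis under mild aqueous conditions, which the lactone and the non-conjugated enone tolerate and which are too weak to enolise the freed methyl ketone toward C9.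

**Step 18**
Reactants: 34 methyl ketone
Product: 36 terminal enol triflate (C9–C(OTf)=CH2), via potassium enolate 35 (not isolated)
Conditions: KN(SiMe3)2 added to 34 and PhNTf2, THF, −78 to 0 °C
Reagents that add atoms: N-phenylbis(trifluoromethanesulfonimide), O=S(=O)(N(c1ccccc1)S(=O)(=O)C(F)(F)F)C(F)(F)F
Why: Kinetic enolisation and O-sulfonylation, in which the hindered amide removes a methyl proton (more acidic than the tertiary lactone C23–H and more accessible than C9–H) and the triflimide already present traps the terminal enolate, any aldol closure onto the neighbouring hindered C16 ketone being reversible.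

**Step 19**
Reactants: 36 enol triflate; 37 5-bromo-2-methylpent-2-ene
Product: 39 CNP0385704.2 (target), via (4-methylpent-3-en-1-yl)zinc bromide 38 (not isolated)
Conditions: 37, Zn, LiCl, THF, 40 °C; then 36, PdCl2(dppf) (5 mol %; dppf = 1,1′-bis(diphenylphosphino)ferrocene), THF, 50 °C
Reagents that add atoms: none
Why: Negishi sp2–sp3 coupling, in which zinc insertion into the primary bromide gives the alkylzinc bromide that transmetallates to the alkenylpalladium formed from the triflate, the chelating diphosphine favouring reductive elimination over β-hydride elimination and leaving ketone and lactone untouched.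

**Compound list**
1 | (R)-carvone, (5R)-2-methyl-5-(prop-1-en-2-yl)cyclohex-2-en-1-one | CC(=C)[C@@H]1CC=C(C)C(=O)C1 | starting material
2 | ozonide of 1 at the isopropenyl group, 3-methyl-3-[(1R)-4-methyl-5-oxocyclohex-3-en-1-yl]-1,2,4-trioxolane | CC1(OCOO1)[C@@H]1CC=C(C)C(=O)C1 | intermediate
3 | (5R)-5-acetyl-2-methylcyclohex-2-en-1-one | CC(=O)[C@@H]1CC=C(C)C(=O)C1 | intermediate
4 | (5R)-2-methyl-5-(2-methyl-1,3-dioxolan-2-yl)cyclohex-2-en-1-one | CC1(OCCO1)[C@@H]1CC=C(C)C(=O)C1 | intermediate
5 | 4-methoxybenzyl alcohol | COc1ccc(CO)cc1 | starting material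
6 | tributyl(iodomethyl)stannane | CCCC[Sn](CCCC)(CCCC)CI | starting material
7 | sodium 4-methoxybenzyl oxide | COc1ccc(CO[Na])cc1 | intermediate
8 | tributyl{[(4-methoxybenzyl)oxy]methyl}stannane | CCCC[Sn](CCCC)(CCCC)COCc1ccc(OC)cc1 | intermediate
9 | {[(4-methoxybenzyl)oxy]methyl}lithium | [Li]COCc1ccc(OC)cc1 | intermediate
10 | (5R)-1-{[(4-methoxybenzyl)oxy]methyl}-2-methyl-5-(2-methyl-1,3-dioxolan-2-yl)cyclohex-2-en-1-ol, both C1 epimers | COc1ccc(COCC2(O)C[C@H](C3(C)OCCO3)CC=C2C)cc1 | intermediate
11 | (5S)-3-{[(4-methoxybenzyl)oxy]methyl}-2-methyl-5-(2-methyl-1,3-dioxolan-2-yl)cyclohex-2-en-1-one (ring atoms are C16, C18, C11, C10, C9, C15 of the target) | COc1ccc(COCC2=C(C)C(=O)C[C@H](C2)C2(C)OCCO2)cc1 | intermediate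
12 | phenyl vinyl sulfone | C=CS(=O)(=O)c1ccccc1 | starting material
13 | allyl iodide, 3-iodoprop-1-ene | C=CCI | starting material
14 | lithium cross-conjugated dienolate of 11 (C15=C16(OLi)–C18=C11) | [Li]OC1=C[C@@H](C2(C)OCCO2)CC(COCc2ccc(OC)cc2)=C1C | intermediate
15 | lithium α-sulfonyl carbanion after the first Michael addition (CH2CH(Li)SO2Ph on C15, trans to the C9 dioxolanyl group) | [Li]C(S(=O)(=O)c1ccccc1)C[C@H]1C(=O)C(C)=C(COCc2ccc(OC)cc2)C[C@@H]1C1(C)OCCO1 | intermediate
16 | lithium enolate C16(OLi)=C18 of the sulfonyl bicyclo[2.2.2]octanone | CC1(OCCO1)[C@H]1C[C@]2(COCc3ccc(OC)cc3)[C@@H](S(=O)(=O)c3ccccc3)C[C@H]1C(O[Li])=C2C | intermediate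
17 | 3-allyl-4-{[(4-methoxybenzyl)oxy]methyl}-3-methyl-7-(2-methyl-1,3-dioxolan-2-yl)-5-(phenylsulfonyl)bicyclo[2.2.2]octan-2-one; dioxolanyl (C9) and sulfonyl (C12) on the side of bridge c, allyl (C20) on the side of bridge a, C19 on the side of bridge b | CC1(OCCO1)[C@H]1C[C@]2(COCc3ccc(OC)cc3)[C@@H](S(=O)(=O)c3ccccc3)C[C@H]1C(=O)[C@]2(C)CC=C | intermediate
18 | C12-lithio derivative of sulfone 17 | CC1(OCCO1)[C@H]1C[C@]2(COCc3ccc(OC)cc3)C([Li])(S(=O)(=O)c3ccccc3)C[C@H]1C(=O)[C@]2(C)CC=C | intermediate
19 | 3-allyl-4-{[(4-methoxybenzyl)oxy]methyl}-3-methyl-7-(2-methyl-1,3-dioxolan-2-yl)bicyclo[2.2.2]octane-2,5-dione (ketones at C16 and C12) | CC1(OCCO1)[C@H]1C[C@]2(COCc3ccc(OC)cc3)C(=O)C[C@H]1C(=O)[C@]2(C)CC=C | intermediate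
20 | potassium enolate C12(OK)=C14 of 19 | CC1(OCCO1)[C@H]1C[C@]2(COCc3ccc(OC)cc3)C(O[K])=C[C@H]1C(=O)[C@]2(C)CC=C | intermediate
21 | C12 enol triflate of 19 (C12(OTf)=C14) | CC1(OCCO1)[C@H]1C[C@]2(COCc3ccc(OC)cc3)C(OS(=O)(=O)C(F)(F)F)=C[C@H]1C(=O)[C@]2(C)CC=C | intermediate
22 | 3-allyl-4-{[(4-methoxybenzyl)oxy]methyl}-3,5-dimethyl-7-(2-methyl-1,3-dioxolan-2-yl)bicyclo[2.2.2]oct-5-en-2-one | CC1(OCCO1)[C@H]1C[C@]2(COCc3ccc(OC)cc3)C(C)=C[C@H]1C(=O)[C@]2(C)CC=C | intermediate
23 | B-alkyl-9-borabicyclo[3.3.1]nonane from 22 (boron on C22) | CC1(OCCO1)[C@H]1C[C@]2(COCc3ccc(OC)cc3)C(C)=C[C@H]1C(=O)[C@]2(C)CCCB1C2CCCC1CCC2 | intermediate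
24 | 3-(3-hydroxypropyl) analogue of 22 (C22–OH, C28–O-4-methoxybenzyl) | CC1(OCCO1)[C@H]1C[C@]2(COCc3ccc(OC)cc3)C(C)=C[C@H]1C(=O)[C@]2(C)CCCO | intermediate
25 | 4-(hydroxymethyl)-3-(3-hydroxypropyl)-3,5-dimethyl-7-(2-methyl-1,3-dioxolan-2-yl)bicyclo[2.2.2]oct-5-en-2-one | CC1(OCCO1)[C@H]1C[C@]2(CO)C(C)=C[C@H]1C(=O)[C@]2(C)CCCO | intermediate
26 | dialdehyde (C28 formyl on C11, 3-oxopropyl on C18) | CC1(OCCO1)[C@H]1C[C@]2(C=O)C(C)=C[C@H]1C(=O)[C@]2(C)CCC=O | intermediate
27 | ethyl (E)-5-(bicyclic C18)-pent-2-enoate with free C28 aldehyde | CC1(OCCO1)[C@H]1C[C@]2(C=O)C(C)=C[C@H]1C(=O)[C@]2(C)CC/C=C/C(=O)OCC | intermediate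
28 | ring B hydroxy ester: C28–OH equatorial, C22–CH2CO2Et equatorial, trans | CC1(OCCO1)[C@H]1C[C@]23C(C)=C[C@H]1C(=O)[C@]2(C)CC[C@@H](CC(=O)OCC)[C@@H]3O | intermediate
29 | ring B keto ester: C28 ketone, C22–CH2CO2Et equatorial | CC1(OCCO1)[C@H]1C[C@]23C(C)=C[C@H]1C(=O)[C@]2(C)CC[C@@H](CC(=O)OCC)C3=O | intermediate
30 | lithium alkoxide of the cis hydroxy ester: C28–O axial, syn to C19 | CC1(OCCO1)[C@H]1C[C@]23C(C)=C[C@H]1C(=O)[C@]2(C)CC[C@@H](CC(=O)OCC)[C@H]3O[Li] | intermediate
31 | cis-fused γ-lactone without the C24 methyl, dioxolane on the C9 arm | CC1(OCCO1)[C@H]1C[C@]23C(C)=C[C@H]1C(=O)[C@]2(C)CC[C@H]1CC(=O)O[C@H]13 | intermediate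
32 | lithium enolate of lactone 31 (C23=C25(OLi)) | CC1(OCCO1)[C@H]1C[C@]23C(C)=C[C@H]1C(=O)[C@]2(C)CC[C@H]1C=C(O[Li])O[C@H]13 | intermediate
33 | α-methyl lactone with target configuration at C22, C23 and C28, dioxolane on the C9 arm | CC1(OCCO1)[C@H]1C[C@]23C(C)=C[C@H]1C(=O)[C@]2(C)CC[C@H]1[C@H](C)C(=O)O[C@H]13 | intermediate
34 | C9 acetyl lactone | CC(=O)[C@H]1C[C@]23C(C)=C[C@H]1C(=O)[C@]2(C)CC[C@H]1[C@H](C)C(=O)O[C@H]13 | intermediate
35 | potassium enolate of the methyl ketone of 34 (terminal) | C=C(O[K])[C@H]1C[C@]23C(C)=C[C@H]1C(=O)[C@]2(C)CC[C@H]1[C@H](C)C(=O)O[C@H]13 | intermediate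
36 | terminal enol triflate on C9 (C9–C(OTf)=CH2) | C=C(OS(=O)(=O)C(F)(F)F)[C@H]1C[C@]23C(C)=C[C@H]1C(=O)[C@]2(C)CC[C@H]1[C@H](C)C(=O)O[C@H]13 | intermediate
37 | 5-bromo-2-methylpent-2-ene | CC(C)=CCCBr | starting material
38 | (4-methylpent-3-en-1-yl)zinc bromide | CC(C)=CCC[Zn]Br | intermediate
39 | CNP0385704.2: bicyclo[2.2.2]octenone with the 6-methylhepta-1,5-dien-2-yl arm on C9 (syn to bridge c), fused ring B and cis-fused α-methyl γ-lactone | C=C(CCC=C(C)C)[C@H]1C[C@]23C(C)=C[C@H]1C(=O)[C@]2(C)CC[C@H]1[C@H](C)C(=O)O[C@H]13 | target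

**Totals and risks**
Total: 19 steps. Longest linear sequence: 18 steps (1 to 39 through steps 1, 2 and 4–19; step 3 is a side branch).

Most likely to fail:

1. Step 6. The alkylation of the crowded, tetrasubstituted enolate 16 next to the quaternary C11 may stall or go to oxygen, and any C12 epimer with the sulfonyl group turned away from bridge c would lose the facial bias at C18. Fallback, setting out from 11 and returning at 17: run the two Michael additions as in step 6 but quench enolate 16 with allyl chloroformate to give the allyl enol carbonate F1; Pd(PPh3)4 in THF at rt (Tsuji decarboxylative allylation) should then transfer the allyl group to C18 within an enolate/π-allylpalladium ion pair, again anti to the sulfonyl group, giving 17.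

2. Step 7. The hindered C12 carbanion may fragment by expelling the C18 enolate (retro-Michael opening of the bicycle), may fail to accept oxygen, or the new ketone may be enolised and oxidised further at C14. Fallback, setting out from 11 and returning at 19: use phenyl vinyl sulfoxide in place of 12 in the cascade of step 6 to give the C12 sulfoxide F2; Pummerer rearrangement (trifluoroacetic anhydride, 2,6-lutidine, CH2Cl2) gives the α-trifluoroacetoxy sulfide F3, and aqueous NaHCO3 hydrolyses it to diketone 19, so that no carbanion at C12 is needed.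

3. Step 15. Hydride may also reach the C16 ketone, or the hindered C28 ketone may be enolised instead of reduced, which would erode chemoselectivity and conversion. Fallback, setting out from 29 and returning at 31: reduce both ketones on purpose with excess LiBH(s-Bu)3 at 0 °C, which after lactonisation gives the C16 carbinol lactone F4, then re-oxidise the single free hydroxyl with Dess–Martin periodinane to return to 31.

**Further compounds**
F1 | step 6 | allyl enol carbonate of enolate 16 | CC1(OCCO1)[C@H]1C[C@]2(COCc3ccc(OC)cc3)[C@@H](S(=O)(=O)c3ccccc3)C[C@H]1C(OC(=O)OCC=C)=C2C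
F2 | step 7 | C12 phenylsulfinyl analogue of 17 (mixture at sulfur) | CC1(OCCO1)[C@H]1C[C@]2(COCc3ccc(OC)cc3)[C@@H](S(=O)c3ccccc3)C[C@H]1C(=O)[C@]2(C)CC=C
F3 | step 7 | C12 α-trifluoroacetoxy phenyl sulfide | CC1(OCCO1)[C@H]1C[C@]2(COCc3ccc(OC)cc3)C(OC(=O)C(F)(F)F)(Sc3ccccc3)C[C@H]1C(=O)[C@]2(C)CC=C
F4 | step 15 | C16 carbinol of lactone 31 | CC1(OCCO1)[C@H]1C[C@]23C(C)=C[C@H]1C(O)[C@]2(C)CC[C@H]1CC(=O)O[C@H]13
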